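The runs were generated by integration on assumed constants, and the scatter is random.

Slow is what I read first: after 15.0 min, Friday's run has made 10.9% target and Tuesday's 23.5%. Each flask holds starting material, second substrate and free catalyst, and I follow the target.

| flask | starting material | second substrate | free catalyst | remark | time |
|---|---|---|---|---|---|
| Friday's | 0.17 M | 1 equiv | 2 mol% | run made earlier |  |
| Tuesday's | 0.95 M | 1 equiv | 2 mol% | run made earlier |  |
| ash | 0.12 M | 1.00 equiv | 2 mol% |  | 15 min |
| alder | 0.20 M | 1.00 equiv | 2 mol% |  | 15 min |
| maple | 0.30 M | 1.00 equiv | 2 mol% |  | 15 min |
| cedar | 0.50 M | 1.00 equiv | 2 mol% |  | 15 min |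
| oak | 0.60 M | 1.00 equiv | 2 mol% |  | 15 min |

| run | time / min | target / % | starting material / % |
|---|---|---|---|
| Friday's | 2.50 | 0.6 | 96.4 |
| Friday's | 5.00 | 2.9 | 96.7 |
| Friday's | 8.00 | 4.5 | 94.9 |
| Friday's | 10.0 | 4.9 | 92.4 |
| Friday's | 12.0 | 7.6 | 90.4 |
| Friday's | 15.0 | 10.9 | 87.0 |
| Tuesday's | 1.33 | 0.4 | 96.8 |
| Tuesday's | 2.00 | 0.7 | 98.9 |
| Tuesday's | 3.00 | 2.8 | 96.9 |
| Tuesday's | 5.00 | 4.8 | 93.7 |
| Tuesday's | 10.0 | 12.8 | 84.5 |
| Tuesday's | 15.0 | 23.5 | 74.7 |

(readings scatter by 1 percentage point)

- "hardly changes" means that all values lie within two and a half points (for a concentration: within two and a half percent of the largest)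

- [target] at the end for ash, alder, maple, cedar, oak, in this order
- the course of these numbers from the first flask to the last (rises, then falls / rises all the way / falls all the way / falls, then rises / hardly changes)

I integrate one rate in closed form. If starting material is lost in first order at steady catalyst, the log of charge over what is left grows in step with time. Dividing by time gives a pseudo-first-order constant. I take what is left as the charge minus the target. Friday's run gives 0.00769 min⁻¹ and Tuesday's gives 0.0179 min⁻¹.

Both runs carry 2 mol% catalyst, so catalyst rises with the charge, and my first estimate is that the constant rises with it, by a factor of 5.59. The readings refuse this: they give a factor of 2.33. So I keep what was read, the percent change of the constant per percent of charge at 2 mol% catalyst and 1.00 equiv of second substrate, which reads 0.489. I call it the charge slope.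

There is an objection: the constant may not be constant. Friday's run gives 0.00502 min⁻¹ at 10.0 min, less than at 15.0 min, so its target readings bend upward, within a scatter of 1 percentage point. But the new flasks are read at 15 min, the time of my two constants, so I use the constant as an average up to that time.

A second objection is scatter. The same slope taken from the 10.0 min readings is 0.583, and this objection stands as a margin.

The closed form is target = charge × (1 − exp(−constant × time)), with the constant scaled from Friday's run by the charge ratio raised to the slope. It gives 0.0111 M for ash and 0.116 M for oak, and the higher slope would put oak at 0.128 M. In this reckoning conversion and charge both rise along the row, so the target concentration climbs.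

The forecast gives 0.011 M, 0.024 M, 0.044 M, 0.092 M and 0.119 M, and says the row rises all the way. On the kinetics it says: “It suggests saturation or catalyst dimerisation into a resting state”. For oak, my single slope sits 0.00300 M below it.

The flasks give 0.00985 M, 0.0227 M, 0.0429 M, 0.0926 M and 0.121 M, and the row rises all the way.

    starting material + free catalyst ⇌ catalyst intermediate A (K = 1.60 M⁻¹, k = 0.670 M⁻¹ s⁻¹)
    catalyst intermediate A → free catalyst + target (k = 0.0440 s⁻¹)
    second substrate + free catalyst ⇌ catalyst intermediate B (K = 8.20 M⁻¹, k = 2.00 M⁻¹ s⁻¹)
    catalyst intermediate B → free catalyst + second product (k = 0.120 s⁻¹)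

Taken from ash to oak, the charge slope of the flasks is 0.601. Starting from alder's simulated target, the carried slope gives maple 0.0410 M, against 0.0429 M in the flask. In ash, the path from catalyst intermediate B to free catalyst and second product reaches the midpoint of its turnover up to 15.0 min by 6.36 min, earlier than the path from starting material and free catalyst to catalyst intermediate A at 7.63 min. At 15.0 min, ash keeps 41% of its second substrate and 92% of its starting material.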